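## The problem

Ainsliadimer A consists of two guaianolide units, A and B, joined through a central cyclopentane (C3, C4, C15, C15′, C4′; guaianolide numbering, primed atoms in the ketone-bearing unit B) that is fused to the five-membered carbocycle of unit A and spiro-linked at C4′ to the five-membered carbocycle of unit B, called ring B5 here, while the cycloheptane of unit B is called ring B7. Each unit is a cis-fused hydroazulene with a trans-fused α-methylene-γ-lactone and an exocyclic methylene at C10 or C10′. Of the eleven stereocentres, C1, C5, C6 and C7 can be taken from the chiral pool, C3, C4 and C4′ are three contiguous fully substituted carbons (two tertiary carbinols and a quaternary spiro centre), and C1′, C5′, C6′ and C7′ must be built on ring B7. Control can be relayed: the convex face of unit A sets C4; the cis ring fusion of the new bicyclo[3.3.0]octane lets C4 dictate C3; the C3 carbinol on C4′ differentiates the two faces of ring B5 and so governs C1′ and C5′; C5′ biases C6′; and the C6′ oxygen can direct C7′. The fragile groups are the two α-methylene lactones (Michael acceptors, base- and light-sensitive), the two 1,1-disubstituted alkenes, the β-hydroxy ketone C3–OH/C3′=O (retro-aldol), the ditertiary diol (ionisation), and C1/C1′, which can epimerise whenever C10/C10′ are ketones. The feature that opens the structure is ring B7 (C1′, C5′, C6′, C7′, C8′, C9′, C10′): it carries oxygen at C6′ and needs an sp2 carbon at C10′ and a functionalised C7′, which makes it an α-oxygenated cycloheptane-1,4-dione in disguise. Such a dione arises when the C1′=C5′ alkene of a spiro cyclopentene is inserted into an oxygenated cyclopentane-1,3-dione enol.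

## Retrosynthesis

**Late unsaturation and the C3′ carbonyl (37 ⇐ 36 ⇐ 35 ⇐ 34 ⇐ 33 ⇐ 32).** The last operations cut no skeletal bond of the core. They remove the C11=C13 and C11′=C13′ double bonds (bis-selenide 34, via bis-selenoxide 35), the C11′–C13′ bond (methylation of 32 to 33) and the C3′ carbonyl (alcohol 36). Carrying the α-methylene lactones earlier would expose two Michael acceptors to light, base and hydrogen. Holding C3′ as an alcohol during the enolate chemistry excludes retro-aldol cleavage of C3–C4′ and enolisation at C2′. Compound 32 has no acceptor left. The forward steps must distinguish the CH2 of lactone B from the CH(CH3) of lactone A, and must place selenium anti to H7 and H7′.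

**Both exocyclic methylenes and the C3′ mask (32 ⇐ 31 ⇐ 30).** C10=C14 and C10′=C14′ are cut together back to the two cycloheptanones of 31. The C3′ carbinol is traced to triketone 30 by a hydroxyl-directed reduction that only a β-hydroxy ketone can undergo. Treating both halves alike costs one methylenation. The C14 carbon of unit A is deliberately given up early, because a 1,1-disubstituted alkene cannot be carried through the photochemical step.

**Lactone B (30 ⇐ 29 ⇐ 28 ⇐ 27 ⇐ 26).** The cuts are O–C12′ (lactonisation) and C7′=C11′ (Wittig olefination of the α-acetoxy ketone). The neighbouring cut, an intramolecular Horner–Wadsworth–Emmons reaction through an ester on O6′, would give a butenolide. Reducing that butenolide adds hydrogen to C7′ from the open face syn to H6′ and gives the cis-lactone. The open-chain (E)-enoate 27 lets the free C6′ hydroxyl of 28 deliver hydrogen to the α face, which gives the trans relationship in 29. The forward reaction must olefinate C7′ and not C10′, and must give the E isomer.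

**Ring B7 (26 ⇐ 25 ⇐ 21 + 24).** The bonds C1′–C10′ and C5′–C6′ are cut, and the C6′–C10′ bond of a cyclobutanol 25 is restored. Other cuts inside ring B7 (C8′–C9′ by metathesis, C1′–C10′ by aldol) would need two stereodefined chains on C1′ and C5′ first. The De Mayo cut needs only a flat cis-alkene and an achiral five-carbon enol. Precursor 21 has lost ring B7, three stereocentres and five carbons. The forward step must add to the face anti to C3, join the acetoxy-bearing carbon to C5′, and find no other alkene in the molecule.

**Spiro ring and alkene position (21 ⇐ 20 ⇐ 19 ⇐ 18).** The dioxolane at C3′ and the C1′=C5′ alkene come from conjugated enone 20 by deconjugative ketalisation. The C3–C4′ bond is cut by an intramolecular aldol reaction, via the unconjugated adduct 19. Closing the central ring at C4–C15 or C15–C15′ would leave the quaternary C4′ to be made intermolecularly. The aldol cut uses two existing carbonyl groups and sets C3 and C4′ in the ring-forming step. Compound 18 is a monomeric guaianolide carrying an achiral cyclopentenone.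

**Arm (18 ⇐ 17 ⇐ 16 ⇐ 13 + 15; 15 ⇐ 14).** The sp3–sp2 bond C15′–C4′ is cut by a B-alkyl Suzuki–Miyaura coupling of the borane 16 from vinyl carbinol 13 with 2-iodocyclopent-2-en-1-one 15, made from 14. Alkylating a cyclopentenone enolate with a neopentyl-type iodide would be the weaker neighbour. The coupling must tolerate a lactone, a ketal and free hydroxyls.

**C4 carbinol (13 ⇐ 12 ⇐ 11).** C15–C15′ is cut to a sulfonium ylide and the spiro-oxirane 12. The C4–O bond comes from hydroxyl-directed epoxidation of allylic alcohol 11, which fixes C4 before any second unit is present.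

**Unit A from the chiral pool (11 ⇐ 10 ⇐ 9 ⇐ 8 ⇐ 7 ⇐ 6 ⇐ 5 ⇐ 4 ⇐ 3 ⇐ 2 ⇐ 1).** These are functional-group changes on the hydroazulene obtained by photorearrangement of α-santonin 1. They comprise reduction of the enone, removal of C14 as formaldehyde (ozonide 6), protection of C10, and transposition of functionality from C3/C4 to C3/C4/C15 through alkene 9 and epoxide 10. C6, C7 and C11 come from santonin, C1 from the rearrangement and C5 from the hydrogenation.

**Enol partner (24 ⇐ 23 ⇐ 22).** The C2–O bond of 24 is cut to acetic acid and the carbenoid from diazo dione 23, made by diazo transfer to cyclopentane-1,3-dione 22.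

## Roads not taken

**Alternative 1:** The cut is C1′–C2′. Diazomethyl ketone A1, with the diazoketone on the quaternary C4′ and a complete ring B7, would be decomposed by Rh2(OAc)4, and the carbenoid carbon would insert into the C1′–H bond to close ring B5 as cyclopentanone A2. Insertion with retention guarantees the cis ring fusion. Ring B7 with its lactone arrives intact, so C5′, C6′ and C7′ never have to be created on the dimer. In that respect this road is better than the chosen one, which must set four centres on ring B7. Its weak points are two. First, A1 already contains the quaternary C4′ bonded to C3, C15′ and C5′, so the hardest bond set of the molecule must be made between two hindered, fully elaborated fragments before the key step. Second, the carbenoid has three 1,5 C–H bonds within reach (C1′–H, C6′–H and C15–H2), so site selectivity is open. A second chiral fragment and a masked C14′ (the pivalate in A2) add steps. The chosen plan sets against this a ring B7 that grows from an achiral five-carbon unit on a substrate whose spiro centre is already in place.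

**Alternative 2:** The cuts are C1′–C5′, C2′–C3′ and C3′–C4′. Allene-yne A3 would be cyclocarbonylated with [Rh(CO)2Cl]2 under CO at the distal allene bond to give alkylidene cyclopentenone A4. This forms rings B5 and B7, the spiro centre and the C3′ carbonyl in one step, and it is more convergent than the chosen plan in bonds formed per step. Its weak points lie in what the product lacks. C1′, C5′ and C6′ are all sp2 in A4. The C6′ oxygen would have to be introduced by allylic oxidation, and three stereocentres set by later reductions on a cross-conjugated dienone. The spiro configuration also depends on the facial selectivity at a tetrasubstituted allene terminus next to a tertiary carbinol. The chosen plan is less convergent, but it delivers the C6′ oxygen, both ring B7 carbonyls and the cis fusion in the ring-forming step.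

**Alternative 3:** The cut is C3–C4. The eight-membered 1,5-diketone A5 would be reduced with SmI2, and the two ketyls would couple across the ring to give the cis-diol A6, closing the cyclopentane of unit A and the central ring at once. Both tertiary carbinols are set in one chelated step. The chosen plan needs an epoxidation, an ylide homologation and an aldol reaction for the same oxygens, so on this point the alternative is better. Its weak points are in the substrate. A5 holds a medium ring that includes the quaternary C4′, and the cyclopentane of unit A is open, so the intact hydroazulene of santonin cannot be used. Unit B must also be complete beforehand, so the problem of ring B7 is only postponed. The facial course of the coupling relative to H1 and H5 rests on conformation alone. The chosen plan offers a shorter route to the core from the chiral pool and a spiro centre that is set under chelation.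

Key step: step 19

Remark: guaianolide numbering with primed locants for unit B is used. Unit A keeps the C11 methyl group (C13) of α-santonin until step 28, so compounds 21 and 26 are 11-methyl lactones. Centres that are destroyed later (C10 of 6, C11′ of 33, C11 and C11′ of 34 and 35) are drawn without configuration.

## Steps

Step 1
Reactants: 1 α-santonin
Product: 2 isophotosantonic lactone (10α-hydroxy-3-oxo-1αH-guai-4-en-12,6α-olide)
Conditions: hν (medium-pressure Hg lamp), AcOH–H2O (1:1), reflux
Reagents that add atoms: water, O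
Why: Photochemical rearrangement of the cross-conjugated cyclohexadienone with capture of the C10 cation by water gives the hydroazulenone; C6, C7 and C11 are untouched and H1 emerges α, the established course for α-santonin in aqueous acetic acid.

Step 2
Reactants: 2 isophotosantonic lactone
Product: 3 10α-hydroxy-3-oxo-1αH,4αH,5αH-guaian-12,6α-olide
Conditions: H2 (1 atm), Pd/C, EtOAc, rt
Reagents that add atoms: none
Why: Heterogeneous hydrogenation of the tetrasubstituted enone from the α face, the face of H1 and away from the β-methyl group on C10, puts H4 and H5 cis to H1 and sets the natural cis ring fusion at C5.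

Step 3
Reactants: 3 10α-hydroxy-3-oxo-1αH,4αH,5αH-guaian-12,6α-olide
Product: 4 3-oxo-1αH,4αH,5αH-guai-10(14)-en-12,6α-olide
Conditions: SOCl2, pyridine, CH2Cl2, −20 → 0 °C
Reagents that add atoms: none
Why: Dehydration of the tertiary alcohol through its chlorosulfite; the α leaving group has no anti-periplanar hydrogen at C1, so elimination should favour the C14 methyl group, and any endocyclic isomer is removed at this early, inexpensive stage.

Step 4
Reactants: 4 3-oxo-1αH,4αH,5αH-guai-10(14)-en-12,6α-olide
Product: 5 3β-hydroxy-1αH,4αH,5αH-guai-10(14)-en-12,6α-olide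
Conditions: NaBH4, MeOH, 0 °C
Reagents that add atoms: none
Why: Borohydride reduces only the cyclopentanone; hydride enters from the convex α face to give the 3β-alcohol, which has H4 anti-periplanar for step 7 and differentiates C3 from the ketone made at C10 in step 5.

Step 5
Reactants: 5 3β-hydroxy-1αH,4αH,5αH-guai-10(14)-en-12,6α-olide
Product: 7 3β-hydroxy-10-oxo-14-nor-1αH,4αH,5αH-guaian-12,6α-olide, via secondary ozonide 6 (not isolated)
Conditions: O3, CH2Cl2, −78 °C; then Me2S, −78 °C → rt
Reagents that add atoms: ozone, [O-][O+]=O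
Why: Ozonolysis of the only alkene with neutral reductive work-up; C14 is removed because a 1,1-disubstituted alkene would compete in the photocycloaddition of step 19, and it returns in step 25.

Step 6
Reactants: 7 3β-hydroxy-10-oxo-14-nor-1αH,4αH,5αH-guaian-12,6α-olide
Product: 8 10,10-ethylenedioxy-3β-hydroxy-14-nor-1αH,4αH,5αH-guaian-12,6α-olide
Conditions: TMSOCH2CH2OTMS, TMSOTf (cat.), CH2Cl2, −78 → −20 °C; then K2CO3, MeOH, 0 °C (cleaves any 3-O-silyl ether)
Reagents that add atoms: 1,2-bis(trimethylsilyloxy)ethane, C[Si](C)(C)OCCO[Si](C)(C)C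
Why: Aprotic, low-temperature ketalisation protects C10 without the protic enolisation that could epimerise C1; the dioxolane then blocks enolisation towards C1 until step 23.

Step 7
Reactants: 8 10,10-ethylenedioxy-3β-hydroxy-14-nor-1αH,4αH,5αH-guaian-12,6α-olide
Product: 9 10,10-ethylenedioxy-14-nor-1αH,5αH-guai-3-en-12,6α-olide
Conditions: Ph2S[OC(CF3)2Ph]2 (Martin sulfurane), CH2Cl2, 0 °C → rt
Reagents that add atoms: none
Why: E2-type dehydration of the secondary alkoxysulfonium ion with the anti-periplanar H4 gives the trisubstituted (Zaitsev) C3=C4 alkene; the C4 centre is erased on purpose.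

Step 8
Reactants: 9 10,10-ethylenedioxy-14-nor-1αH,5αH-guai-3-en-12,6α-olide
Product: 10 3α,4α-epoxy-10,10-ethylenedioxy-14-nor-1αH,5αH-guaian-12,6α-olide
Conditions: mCPBA, NaHCO3, CH2Cl2, 0 °C
Reagents that add atoms: 3-chloroperoxybenzoic acid, OOC(=O)c1cccc(Cl)c1
Why: Prilezhaev epoxidation of the trisubstituted alkene from the convex α face of the cis-fused bicycle, the face of H1 and H5.

Step 9
Reactants: 10 3α,4α-epoxy-10,10-ethylenedioxy-14-nor-1αH,5αH-guaian-12,6α-olide
Product: 11 10,10-ethylenedioxy-3α-hydroxy-14-nor-1αH,5αH-guai-4(15)-en-12,6α-olide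
Conditions: Al(OiPr)3, toluene, reflux
Reagents that add atoms: none
Why: Aluminium-alkoxide-mediated isomerisation of a trisubstituted epoxide to the allylic alcohol by syn removal of a C15 methyl hydrogen, the route used to 3-hydroxy-4(15)-ene guaianolides; the C3–O bond and its α configuration are kept.

Step 10
Reactants: 11 10,10-ethylenedioxy-3α-hydroxy-14-nor-1αH,5αH-guai-4(15)-en-12,6α-olide
Product: 12 4α,15-epoxy-10,10-ethylenedioxy-3α-hydroxy-14-nor-1αH,5αH-guaian-12,6α-olide
Conditions: VO(acac)2 (cat.), t-BuOOH, CH2Cl2, 0 °C → rt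
Reagents that add atoms: tert-butyl hydroperoxide, CC(C)(C)OO
Why: Hydroxyl-directed epoxidation delivers oxygen syn to the 3α-hydroxyl, which is also the convex face; the oxirane oxygen is therefore α at C4, and this sets the C4 carbinol centre of the target.

Step 11
Reactants: 12 4α,15-epoxy-10,10-ethylenedioxy-3α-hydroxy-14-nor-1αH,5αH-guaian-12,6α-olide
Product: 13 4β-vinyl-3α,4α-diol (10,10-ethylenedioxy-3α,4α-dihydroxy-15-methylene-14-nor-1αH,5αH-guaian-12,6α-olide; the new carbon is C15′)
Conditions: Me3S+ I−, n-BuLi, THF, −10 °C → rt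
Reagents that add atoms: trimethylsulfonium iodide, C[S+](C)C.[I-]
Why: The sulfonium ylide opens the 2,2-disubstituted oxirane at its CH2 terminus (C15) and the betaine loses dimethyl sulfide, a one-carbon homologation of an epoxide to an allylic alcohol; C4 keeps its C–O bond and configuration, and the hindered α-methyl lactone should survive at this temperature.

Step 12
Reactants: 14 cyclopent-2-en-1-one
Product: 15 2-iodocyclopent-2-en-1-one
Conditions: I2, pyridine, CH2Cl2, 0 °C → rt
Reagents that add atoms: iodine, II
Why: α-Iodination of a cyclic enone by pyridine-mediated addition–elimination, a standard route to 2-iodoenones for cross-coupling.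

Step 13
Reactants: 13 4β-vinyl-3α,4α-diol; 15 2-iodocyclopent-2-en-1-one
Product: 17 diol enone (C4 carries OH α and a 2-(5-oxocyclopent-1-en-1-yl)ethyl group β), via B-alkyl-9-BBN adduct 16 (not isolated)
Conditions: 9-BBN (excess), THF, rt; then 15, PdCl2(dppf) (cat.), AsPh3, Cs2CO3, DMF–THF–H2O, rt
Reagents that add atoms: none
Why: Anti-Markovnikov hydroboration of the monosubstituted alkene and B-alkyl Suzuki–Miyaura coupling with the 2-iodoenone form the sp3–sp2 bond C15′–C4′ under conditions that leave the lactone, ketal and free hydroxyls alone.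

Step 14
Reactants: 17 diol enone
Product: 18 4α-hydroxy-3-ketone (3-oxo analogue of 17)
Conditions: IBX, DMSO, rt
Reagents that add atoms: none
Why: IBX oxidises the secondary C3 carbinol to the ketone and does not cleave the bond to the adjacent tertiary carbinol.

Step 15
Reactants: 18 4α-hydroxy-3-ketone
Product: 20 conjugated spiro enone aldol (C3–C4′ bond; 3α,4α-diol; C3′ ketone; C2′=C1′), via unconjugated spiro aldol 19 (not isolated)
Conditions: DBU, LiCl, MeCN, rt
Reagents that add atoms: none
Why: Reversible vinylogous enolisation at C1′ gives the extended dienolate, whose α carbon C4′ is the only position that can reach the lithium-chelated C3 ketone in a five-membered (5-exo-trig) aldol closure; the cis fusion of the new bicyclo[3.3.0]octane forces C3–OH α, the O–Li–O bridge between the C3 oxygen and the C3′ carbonyl sets C4′ with C3′ syn to the hydroxyl, and conjugation of the alkene into C2′=C1′ drains the equilibrium.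

Step 16
Reactants: 20 conjugated spiro enone aldol
Product: 21 spiro cyclopentene bis-dioxolane (C3′ and C10 dioxolanes; C1′=C5′; 3α,4α-diol; 11α-methyl lactone)
Conditions: HOCH2CH2OH, p-TsOH·H2O (cat.), 4 Å MS, CH2Cl2, rt
Reagents that add atoms: ethylene glycol, OCCO
Why: Acid-catalysed ketalisation through the dienol ether (γ-deprotonation at C5′, protonation at C2′) moves the alkene out of conjugation to C1′=C5′, as with steroidal enones; C4′ is quaternary, so only C5′ offers γ-hydrogens, and the mild conditions spare the ditertiary diol.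

Step 17
Reactants: 22 cyclopentane-1,3-dione
Product: 23 2-diazocyclopentane-1,3-dione
Conditions: 4-acetamidobenzenesulfonyl azide, Et3N, MeCN, 0 °C → rt
Reagents that add atoms: 4-acetamidobenzenesulfonyl azide, CC(=O)Nc1ccc(cc1)S(=O)(=O)N=[N+]=[N-]
Why: Regitz diazo transfer to the acidic C2 of a cyclic 1,3-dione.

Step 18
Reactants: 23 2-diazocyclopentane-1,3-dione
Product: 24 2-acetoxy-3-hydroxycyclopent-2-en-1-one
Conditions: Rh2(OAc)4 (1 mol %), AcOH, CH2Cl2, 40 °C
Reagents that add atoms: acetic acid, CC(=O)O
Why: O–H insertion of the rhodium carbenoid into the carboxylic acid gives the 2-acyloxy dione cleanly mono-oxygenated; the product exists as the enol.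

Step 19
Reactants: 21 spiro cyclopentene bis-dioxolane; 24 2-acetoxy-3-hydroxycyclopent-2-en-1-one
Product: 26 ring B7 acetoxy diketone (1′αH, 5′αH, 6′α-OAc; ketones at C7′ and C10′), via cyclobutanol photoadduct 25 (not isolated)
Conditions: hν (λ > 250 nm, Vycor filter), 24 (4 equiv, in portions), MeCN, 0 °C; then Et3N (0.2 equiv), CH2Cl2, rt
Reagents that add atoms: none
Why: Excitation of the enolised dione 24 (an enone chromophore) and triplet [2+2] photocycloaddition across C1′=C5′ give cyclobutanol 25, whose β-hydroxy ketone opens by retro-aldol cleavage of the C10′–C6′ bond, so the alkene carbons are inserted into the five-membered dione; this is the De Mayo reaction of a cyclic 1,3-dione enol with a cycloalkene. Ring B7 is therefore closed by intermolecular annulation (bonds C1′–C10′ and C5′–C6′) followed by strain-releasing fragmentation of the bicyclo[3.2.0]heptanone, not by a cyclisation, and it emerges with carbonyls at C10′ and C7′ and the acetoxy group at C6′. C1′ and C5′ are set together: the cyclobutane can only be cis-fused to ring B5, and the enol approaches the cyclopentene face that carries the C15′ methylene, anti to the fully substituted carbinol C3 on the neighbouring spiro carbon. Regiochemistry (hydroxy-bearing β carbon to C1′, acetoxy-bearing α carbon to C5′) rests on first bond formation between the enone β carbon and the alkene terminus remote from the quaternary C4′; the bias is steric only and is the main uncertainty of the step. C6′ is created when the enol released by the retro-aldol step ketonises; kinetic protonation anti to C4′ would give the cis isomer, so the crude diketone is equilibrated with triethylamine through the more acidic α-acyloxy C6′–H to the isomer with the acetoxy group trans to C4′, while the less acidic ring-fusion proton C1′–H should be left alone. Chemoselectivity requires the cyclopentene to be the only alkene of 21, which is why C10 is a ketal and lactone A still carries its methyl group; the enol is used in excess to offset its photodimerisation.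

Step 20
Reactants: 26 ring B7 acetoxy diketone
Product: 27 (E)-enoate (C7′=C11′H–CO2Me with the ester anti to C6′; 6′α-OAc; C10′ ketone)
Conditions: Ph3P=CHCO2Me, toluene, 90 °C
Reagents that add atoms: methyl (triphenylphosphoranylidene)acetate, COC(=O)C=P(c1ccccc1)(c1ccccc1)c1ccccc1
Why: Stabilised ylides olefinate α-acyloxy ketones but not unactivated ketones at this temperature, so the Wittig reaction is confined to C7′; the ester turns away from the branched C6′ to give the E isomer, which cannot lactonise, and the near-neutral conditions spare C1′.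

Step 21
Reactants: 27 (E)-enoate
Product: 28 6′α-alcohol (E)-enoate
Conditions: K2CO3 (cat.), MeOH, 0 °C
Reagents that add atoms: none
Why: Mild transesterification removes the allylic secondary acetate; the C3′ dioxolane excludes retro-aldol cleavage under base, and the E geometry prevents closure to a butenolide.

Step 22
Reactants: 28 6′α-alcohol (E)-enoate
Product: 29 7′αH hydroxy ester (C7′ carries CH2CO2Me β; 6′α-OH)
Conditions: H2 (1 atm), [Ir(cod)(PCy3)(py)]PF6 (5 mol %), CH2Cl2, 0 °C → rt
Reagents that add atoms: none
Why: Hydroxyl-directed homogeneous hydrogenation: the cationic iridium binds the C6′ hydroxyl and delivers H2 to the same (α) face of the exocyclic alkene, so H7′ enters cis to the oxygen and the acetate side chain becomes β, the trans arrangement that an undirected reduction from the open face would not give.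

Step 23
Reactants: 29 7′αH hydroxy ester
Product: 30 triketone bis-lactone (ketones at C3′, C10 and C10′; trans-fused lactone B; 3α,4α-diol; 11α-methyl lactone A)
Conditions: 1 M HCl, THF, rt
Reagents that add atoms: water, O
Why: Aqueous acid hydrolyses both dioxolanes and lactonises the trans γ-hydroxy ester to the trans-fused lactone; the β-hydroxy ketone has no hydrogen on C4′ and cannot dehydrate, and the acid exposure is kept short to limit enolisation towards C1 and C1′.

Step 24
Reactants: 30 triketone bis-lactone
Product: 31 3′-alcohol diketone (C3′–OH cis to C15′; ketones at C10 and C10′)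
Conditions: Me4NBH(OAc)3, AcOH–MeCN, −20 °C → rt
Reagents that add atoms: none
Why: Evans–Saksena reduction: the triacetoxyborohydride exchanges with the C3 hydroxyl and delivers hydride intramolecularly to the β-hydroxy ketone C3′ only, since the C10 and C10′ ketones have no suitably placed hydroxyl; hydride arrives from the C3 side, and the temporary carbinol masks C3′ against enolisation and retro-aldol cleavage.

Step 25
Reactants: 31 3′-alcohol diketone
Product: 32 bis(exocyclic methylene) compound (C10=C14 and C10′=C14′)
Conditions: Zn, CH2Br2, TiCl4, THF–CH2Cl2, 0 °C → rt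
Reagents that add atoms: dibromomethane, BrCBr
Why: Takai–Lombardo methylenation is non-basic and tolerates lactones and free hydroxyls; it converts both cycloheptanones without epimerising C1 or C1′.

Step 26
Reactants: 32 bis(exocyclic methylene) compound
Product: 33 11′-methyl lactone (both C11′ epimers serve)
Conditions: LDA (4.1 equiv), THF, −78 °C; then MeI, −78 → −40 °C
Reagents that add atoms: iodomethane, CI
Why: After the three alkoxides, kinetic deprotonation occurs faster at the unsubstituted α-CH2 of lactone B than at the tertiary α-CH of lactone A, and enolate methylation brings both lactones to the same α-methyl state.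

Step 27
Reactants: 33 11′-methyl lactone
Product: 34 11,11′-bis(phenylseleno) bis-lactone
Conditions: LDA (6 equiv), THF, −78 °C; then PhSeSePh, HMPA, −78 → −40 °C
Reagents that add atoms: diphenyl diselenide, c1ccc(cc1)[Se][Se]c1ccccc1
Why: Selenenylation of both lactone enolates; the diselenide is chosen because it does not add to the exocyclic alkenes, and selenium is expected to enter anti to H7 and H7′ as in santonin-derived guaianolide lactones.

Step 28
Reactants: 34 11,11′-bis(phenylseleno) bis-lactone
Product: 36 3′-hydroxy-3′-deoxoainsliadimer A, via bis-selenoxide 35 (not isolated)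
Conditions: 30% H2O2, pyridine, CH2Cl2, 0 °C → rt
Reagents that add atoms: none
Why: Oxidation to the selenoxides and syn-elimination; with selenium anti to H7 and H7′ only the methyl hydrogens are in reach, so both α-methylene lactones form, and pyridine suppresses epoxidation of the exocyclic alkenes by peroxyseleninic acid.

Step 29
Reactants: 36 3′-hydroxy-3′-deoxoainsliadimer A
Product: 37 ainsliadimer A
Conditions: IBX, DMSO, rt
Reagents that add atoms: none
Why: The C3′ carbinol is the only secondary alcohol left; IBX oxidises it under neutral conditions without touching the tertiary diol, the alkenes or the α-methylene lactones, so the retro-aldol-prone β-hydroxy ketone appears only in the last step.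

## Compound list

1 | α-santonin | C[C@H]1[C@@H]2CC[C@]3(C=CC(=O)C(=C3[C@H]2OC1=O)C)C | starting material
2 | isophotosantonic lactone (10α-hydroxy-3-oxo-1αH-guai-4-en-12,6α-olide) | C[C@@H]1C(=O)O[C@@H]2C3=C(C)C(=O)C[C@H]3[C@](C)(O)CC[C@@H]12 | intermediate
3 | 10α-hydroxy-3-oxo-1αH,4αH,5αH-guaian-12,6α-olide | C[C@@H]1C(=O)O[C@@H]2[C@H]3[C@@H](C)C(=O)C[C@H]3[C@](C)(O)CC[C@@H]12 | intermediate
4 | 3-oxo-1αH,4αH,5αH-guai-10(14)-en-12,6α-olide | C[C@@H]1C(=O)O[C@@H]2[C@H]3[C@@H](C)C(=O)C[C@H]3C(=C)CC[C@@H]12 | intermediate
5 | 3β-hydroxy-1αH,4αH,5αH-guai-10(14)-en-12,6α-olide | C[C@@H]1C(=O)O[C@@H]2[C@H]3[C@@H](C)[C@@H](O)C[C@H]3C(=C)CC[C@@H]12 | intermediate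
6 | secondary ozonide of 5 (spiro-1,2,4-trioxolane at C10) | C[C@@H]1C(=O)O[C@@H]2[C@H]3[C@@H](C)[C@@H](O)C[C@H]3C4(OOCO4)CC[C@@H]12 | intermediate
7 | 3β-hydroxy-10-oxo-14-nor-1αH,4αH,5αH-guaian-12,6α-olide | C[C@@H]1C(=O)O[C@@H]2[C@H]3[C@@H](C)[C@@H](O)C[C@H]3C(=O)CC[C@@H]12 | intermediate
8 | 10,10-ethylenedioxy-3β-hydroxy-14-nor-1αH,4αH,5αH-guaian-12,6α-olide | C[C@@H]1C(=O)O[C@@H]2[C@H]3[C@@H](C)[C@@H](O)C[C@H]3C4(OCCO4)CC[C@@H]12 | intermediate
9 | 10,10-ethylenedioxy-14-nor-1αH,5αH-guai-3-en-12,6α-olide | C[C@@H]1C(=O)O[C@@H]2[C@H]3C(C)=CC[C@H]3C4(OCCO4)CC[C@@H]12 | intermediate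
10 | 3α,4α-epoxy-10,10-ethylenedioxy-14-nor-1αH,5αH-guaian-12,6α-olide | C[C@@H]1C(=O)O[C@@H]2[C@H]3[C@]4(C)O[C@@H]4C[C@H]3C5(OCCO5)CC[C@@H]12 | intermediate
11 | 10,10-ethylenedioxy-3α-hydroxy-14-nor-1αH,5αH-guai-4(15)-en-12,6α-olide | C[C@@H]1C(=O)O[C@@H]2[C@H]3C(=C)[C@H](O)C[C@H]3C4(OCCO4)CC[C@@H]12 | intermediate
12 | 4α,15-epoxy-10,10-ethylenedioxy-3α-hydroxy-14-nor-1αH,5αH-guaian-12,6α-olide | C[C@@H]1C(=O)O[C@@H]2[C@H]3[C@@]4(CO4)[C@H](O)C[C@H]3C5(OCCO5)CC[C@@H]12 | intermediate
13 | 4β-vinyl-3α,4α-diol (10,10-ethylenedioxy-3α,4α-dihydroxy-15-methylene-14-nor-1αH,5αH-guaian-12,6α-olide) | C[C@@H]1C(=O)O[C@@H]2[C@H]3[C@@](O)(C=C)[C@H](O)C[C@H]3C4(OCCO4)CC[C@@H]12 | intermediate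
14 | cyclopent-2-en-1-one | O=C1C=CCC1 | starting material
15 | 2-iodocyclopent-2-en-1-one | O=C1C(I)=CCC1 | intermediate
16 | B-alkyl-9-BBN adduct of 13 (boron on C15′) | C[C@@H]1C(=O)O[C@@H]2[C@H]3[C@@](O)(CCB4C5CCCC4CCC5)[C@H](O)C[C@H]3C6(OCCO6)CC[C@@H]12 | intermediate
17 | diol enone (3α,4α-diol; C4 carries a 2-(5-oxocyclopent-1-en-1-yl)ethyl group β) | C[C@@H]1C(=O)O[C@@H]2[C@H]3[C@@](O)(CCC4=CCCC4=O)[C@H](O)C[C@H]3C5(OCCO5)CC[C@@H]12 | intermediate
18 | 4α-hydroxy-3-ketone with the 2-(5-oxocyclopent-1-en-1-yl)ethyl arm | C[C@@H]1C(=O)O[C@@H]2[C@H]3[C@@](O)(CCC4=CCCC4=O)C(=O)C[C@H]3C5(OCCO5)CC[C@@H]12 | intermediate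
19 | unconjugated spiro aldol (C3–C4′ bond; 3α,4α-diol; C3′ ketone; C1′=C5′) | C[C@@H]1C(=O)O[C@@H]2[C@@H]3[C@@H](C[C@@]4(O)[C@]3(O)CC[C@]43C(=O)CC=C3)C5(OCCO5)CC[C@@H]12 | intermediate
20 | conjugated spiro enone aldol (C3′ ketone; C2′=C1′) | C[C@@H]1C(=O)O[C@@H]2[C@@H]3[C@@H](C[C@@]4(O)[C@]3(O)CC[C@]43C(=O)C=CC3)C5(OCCO5)CC[C@@H]12 | intermediate
21 | spiro cyclopentene bis-dioxolane (C3′ and C10 dioxolanes; C1′=C5′; 3α,4α-diol; 11α-methyl lactone) | C[C@@H]1C(=O)O[C@@H]2[C@@H]3[C@@H](C[C@@]4(O)[C@]3(O)CC[C@]43C5(OCCO5)CC=C3)C6(OCCO6)CC[C@@H]12 | intermediate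
22 | cyclopentane-1,3-dione | O=C1CCC(=O)C1 | starting material
23 | 2-diazocyclopentane-1,3-dione | O=C1CCC(=O)C1=[N+]=[N-] | intermediate
24 | 2-acetoxy-3-hydroxycyclopent-2-en-1-one | CC(=O)OC1=C(O)CCC1=O | intermediate
25 | cyclobutanol photoadduct (cis-anti-cis; C10′–OH, C6′–OAc, C7′ ketone) | C[C@@H]1C(=O)O[C@@H]2[C@@H]3[C@@H](C[C@@]4(O)[C@]3(O)CC[C@]43C5(OCCO5)C[C@H]4[C@]7(O)CCC(=O)[C@]7(OC(C)=O)[C@H]43)C6(OCCO6)CC[C@@H]12 | intermediate
26 | ring B7 acetoxy diketone (1′αH, 5′αH, 6′α-OAc; C7′ and C10′ ketones; C3′ and C10 dioxolanes) | C[C@@H]1C(=O)O[C@@H]2[C@@H]3[C@@H](C[C@@]4(O)[C@]3(O)CC[C@]43C5(OCCO5)C[C@H]4C(=O)CCC(=O)[C@H](OC(C)=O)[C@H]43)C6(OCCO6)CC[C@@H]12 | intermediate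
27 | (E)-enoate (C7′=C11′H–CO2Me; 6′α-OAc) | C[C@@H]1C(=O)O[C@@H]2[C@@H]3[C@@H](C[C@@]4(O)[C@]3(O)CC[C@]43C5(OCCO5)C[C@H]4C(=O)CC/C(=C\C(=O)OC)[C@H](OC(C)=O)[C@H]43)C6(OCCO6)CC[C@@H]12 | intermediate
28 | 6′α-alcohol (E)-enoate | C[C@@H]1C(=O)O[C@@H]2[C@@H]3[C@@H](C[C@@]4(O)[C@]3(O)CC[C@]43C5(OCCO5)C[C@H]4C(=O)CC/C(=C\C(=O)OC)[C@H](O)[C@H]43)C6(OCCO6)CC[C@@H]12 | intermediate
29 | 7′αH hydroxy ester (6′α-OH; 7′β-CH2CO2Me) | C[C@@H]1C(=O)O[C@@H]2[C@@H]3[C@@H](C[C@@]4(O)[C@]3(O)CC[C@]43C5(OCCO5)C[C@H]4C(=O)CC[C@@H](CC(=O)OC)[C@H](O)[C@H]43)C6(OCCO6)CC[C@@H]12 | intermediate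
30 | triketone bis-lactone (C3′, C10, C10′ ketones; trans lactone B; 11α-methyl lactone A) | C[C@@H]1C(=O)O[C@@H]2[C@@H]3[C@@H](C[C@@]4(O)[C@]3(O)CC[C@]43C(=O)C[C@H]4C(=O)CC[C@H]5CC(=O)O[C@@H]5[C@H]43)C(=O)CC[C@@H]12 | intermediate
31 | 3′-alcohol diketone (C3′–OH cis to C15′; C10 and C10′ ketones) | C[C@@H]1C(=O)O[C@@H]2[C@@H]3[C@@H](C[C@@]4(O)[C@]3(O)CC[C@]43[C@@H](O)C[C@H]4C(=O)CC[C@H]5CC(=O)O[C@@H]5[C@H]43)C(=O)CC[C@@H]12 | intermediate
32 | bis(exocyclic methylene) compound (C10=C14, C10′=C14′; 3′-OH) | C[C@@H]1C(=O)O[C@@H]2[C@@H]3[C@@H](C[C@@]4(O)[C@]3(O)CC[C@]43[C@@H](O)C[C@H]4C(=C)CC[C@H]5CC(=O)O[C@@H]5[C@H]43)C(=C)CC[C@@H]12 | intermediate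
33 | 11′-methyl lactone (C11′ epimers) | C[C@@H]1C(=O)O[C@@H]2[C@@H]3[C@@H](C[C@@]4(O)[C@]3(O)CC[C@]43[C@@H](O)C[C@H]4C(=C)CC[C@H]5C(C)C(=O)O[C@@H]5[C@H]43)C(=C)CC[C@@H]12 | intermediate
34 | 11,11′-bis(phenylseleno) bis-lactone (selenium expected anti to H7 and H7′) | CC1([Se]c7ccccc7)C(=O)O[C@@H]2[C@@H]3[C@@H](C[C@@]4(O)[C@]3(O)CC[C@]43[C@@H](O)C[C@H]4C(=C)CC[C@H]5C(C)([Se]c6ccccc6)C(=O)O[C@@H]5[C@H]43)C(=C)CC[C@@H]12 | intermediate
35 | bis-selenoxide of 34 | CC1([Se](=O)c7ccccc7)C(=O)O[C@@H]2[C@@H]3[C@@H](C[C@@]4(O)[C@]3(O)CC[C@]43[C@@H](O)C[C@H]4C(=C)CC[C@H]5C(C)([Se](=O)c6ccccc6)C(=O)O[C@@H]5[C@H]43)C(=C)CC[C@@H]12 | intermediate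
36 | 3′-hydroxy-3′-deoxoainsliadimer A | C=C1C(=O)O[C@@H]2[C@@H]3[C@@H](C[C@@]4(O)[C@]3(O)CC[C@]43[C@@H](O)C[C@H]4C(=C)CC[C@H]5C(=C)C(=O)O[C@@H]5[C@H]43)C(=C)CC[C@@H]12 | intermediate
37 | ainsliadimer A | C=C1C(=O)O[C@@H]2[C@@H]3[C@@H](C[C@@]4(O)[C@]3(O)CC[C@]43C(=O)C[C@H]4C(=C)CC[C@H]5C(=C)C(=O)O[C@@H]5[C@H]43)C(=C)CC[C@@H]12 | target

## Step count and least certain steps

Total step count: 29. Longest linear sequence: 26 steps from α-santonin (steps 1–11, 13–16 and 19–29). Steps 12, 17 and 18 prepare the two small partners.

**Step 19 (key step).** The most likely failure is poor regioselectivity of bond formation at the two alkene carbons, because the only bias is the steric difference between C1′ and C5′. Inefficient capture of the hindered cyclopentene by the free, self-dimerising enol and incomplete equilibration at C6′ are the next concerns. The fallback separates cycloaddition from fragmentation. Enol 24 is silylated (TBSCl, imidazole) to 2-acetoxy-3-(tert-butyldimethylsilyloxy)cyclopent-2-en-1-one F1, an ordinary enone chromophore without an acidic enol. Its [2+2] photocycloaddition with 21 gives the isolable cyclobutane silyl ether F2, from which regio- and stereoisomers can be separated. Buffered fluoride (TBAF, AcOH) then releases the cyclobutanol and triggers the retro-aldol opening. The sequence sets out from 21 and returns to the route at 26.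

**Step 15.** The aldol equilibrium may lie on the side of the open, more substituted enone 18. Reversible oxa-Michael addition of the hydroxyls may compete, and the spiro centre may form as a mixture if the chelate is loose. The fallback is a reductive aldol cyclisation. Conjugate reduction of 18 with [(Ph3P)CuH]6 generates the C4′ copper enolate regiospecifically, and it adds irreversibly to the C3 ketone to give the saturated spiro ketol F3. Dehydrogenation with IBX (DMSO, 70 °C) can occur only towards C2′–C1′ and returns to the route at 20.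

**Step 16.** Alkene migration may be incomplete and give a mixture of allylic and homoallylic ketals. Glycol may add to the unhindered β carbon C1′, or the acid may ionise the ditertiary diol. The fallback sets out from 20 and moves the alkene under kinetic control: KHMDS at −78 °C forms the dienolate, and an acetic acid quench protonates C2′ to give the β,γ-enone 19, which is isolated this time. Aprotic ketalisation (TMSOCH2CH2OTMS, TMSOTf, −78 °C) without equilibration returns to the route at 21. No new compound is needed.

**Step 20.** Olefination of the hindered α-acetoxy ketone may be slow, and prolonged heating may erode E selectivity or cost the acetate. The fallback replaces the Wittig reaction by addition and elimination. A Reformatsky reaction of 26 (activated Zn, BrCH2CO2Me, THF, 0 °C) adds to the more electrophilic α-acyloxy ketone to give the β-hydroxy ester F4. Dehydration with the Martin sulfurane then forms the conjugated ester with the ester group turned away from C6′ and returns to the route at 27.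

**Step 26.** Kinetic discrimination between the two lactones may be insufficient, leading to partial deprotonation and methylation of lactone A. The fallback uses thermodynamic activation. Claisen formylation of 32 (NaH, HCO2Et) can form a stabilised enolate only at the CH2 lactone and gives the hydroxymethylene lactone F5. C-methylation (MeI, K2CO3, acetone) gives the formyl methyl lactone F6. Deformylation (K2CO3, MeOH), which also cleaves any O-formates, returns to the route at 33.

## Further compounds

F1 | step 19 | 2-acetoxy-3-(tert-butyldimethylsilyloxy)cyclopent-2-en-1-one | CC(=O)OC1=C(O[Si](C)(C)C(C)(C)C)CCC1=O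
F2 | step 19 | cyclobutane silyl ether photoadduct (C10′–OTBS, C6′–OAc, C7′ ketone) | C[C@@H]1C(=O)O[C@@H]2[C@@H]3[C@@H](C[C@@]4(O)[C@]3(O)CC[C@]43C5(OCCO5)C[C@H]4[C@]7(O[Si](C)(C)C(C)(C)C)CCC(=O)[C@]7(OC(C)=O)[C@H]43)C6(OCCO6)CC[C@@H]12
F3 | step 15 | saturated spiro ketol (C3–C4′ bond; C3′ ketone; no alkene in ring B5) | C[C@@H]1C(=O)O[C@@H]2[C@@H]3[C@@H](C[C@@]4(O)[C@]3(O)CC[C@]43C(=O)CCC3)C5(OCCO5)CC[C@@H]12
F0 | step 16 | none | none
F4 | step 20 | β-hydroxy ester (C7′ carries OH and CH2CO2Me; 6′α-OAc) | C[C@@H]1C(=O)O[C@@H]2[C@@H]3[C@@H](C[C@@]4(O)[C@]3(O)CC[C@]43C5(OCCO5)C[C@H]4C(=O)CCC(O)(CC(=O)OC)[C@H](OC(C)=O)[C@H]43)C6(OCCO6)CC[C@@H]12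
F5 | step 26 | 11′-hydroxymethylene lactone | C[C@@H]1C(=O)O[C@@H]2[C@@H]3[C@@H](C[C@@]4(O)[C@]3(O)CC[C@]43[C@@H](O)C[C@H]4C(=C)CC[C@H]5C(=CO)C(=O)O[C@@H]5[C@H]43)C(=C)CC[C@@H]12
F6 | step 26 | 11′-formyl-11′-methyl lactone | C[C@@H]1C(=O)O[C@@H]2[C@@H]3[C@@H](C[C@@]4(O)[C@]3(O)CC[C@]43[C@@H](O)C[C@H]4C(=C)CC[C@H]5C(C)(C=O)C(=O)O[C@@H]5[C@H]43)C(=C)CC[C@@H]12
A1 | alternative 1 | diazomethyl ketone on C4′ (diol acetonide, C14′ pivalate) | C1C(=O)O[C@@H]2[C@@H]3[C@@H](C[C@@]4(OC(C)(C)O5)[C@]35CC[C@@]4(C(=O)C=[N+]=[N-])[C@H]6C[C@@H](COC(=O)C(C)(C)C)CC[C@H]7CC(=O)O[C@@H]76)C(=C)CC[C@@H]12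
A2 | alternative 1 | ring B5 cyclopentanone (diol acetonide, C14′ pivalate) | C1C(=O)O[C@@H]2[C@@H]3[C@@H](C[C@@]4(OC(C)(C)O5)[C@]35CC[C@]46C(=O)C[C@H]8[C@@H](COC(=O)C(C)(C)C)CC[C@H]7CC(=O)O[C@@H]7[C@H]86)C(=C)CC[C@@H]12
A3 | alternative 2 | cyclopentylidene allene-yne (C10′ dioxolane) | C1C(=O)O[C@@H]2[C@@H]3[C@@H](C[C@@]4(O)[C@]3(O)CCC4=C=C[C@H](CC(=O)OC)CCC5(OCCO5)C#C)C(=C)CC[C@@H]12
A4 | alternative 2 | spiro 4-alkylidene cyclopentenone (rings B5 and B7 formed, C10′ dioxolane) | C1C(=O)O[C@@H]2[C@@H]3[C@@H](C[C@@]4(O)[C@]3(O)CC[C@]45C(=O)C=C6C5=C[C@H](CC(=O)OC)CCC67OCCO7)C(=C)CC[C@@H]12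
A5 | alternative 3 | eight-membered 1,5-diketone (C3 and C4 ketones, C3′ dioxolane) | C1C(=O)O[C@@H]2[C@@H]3[C@@H](CC(=O)[C@]4(CCC3=O)C6(OCCO6)C[C@H]5C(=C)CC[C@H]7CC(=O)O[C@@H]7[C@H]54)C(=C)CC[C@@H]12
A6 | alternative 3 | bis-des-methylene ainsliadimer A C3′ dioxolane | C1C(=O)O[C@@H]2[C@@H]3[C@@H](C[C@@]4(O)[C@]3(O)CC[C@]43C6(OCCO6)C[C@H]4C(=C)CC[C@H]5CC(=O)O[C@@H]5[C@H]43)C(=C)CC[C@@H]12
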